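## Retrosynthetic overview

- **Feature:** in ring B (the resorcinol ring), C1′ is the carbon bonded to benzofuran C2, and it is flanked by prenyl groups on C2′ and C6′. The hydroxyls on C3′ and C5′ leave the open carbon C4′ between them as the easiest site for an electrophile. Ring B is therefore grown with both prenyl groups already in place, not prenylated afterwards.
- **Disconnections of ring B:** 26 ⇒ (MOM removal, dehydrogenation, loss of CO2Me) cyclohexane-1,3-dione ester 19 ⇒ Michael–Claisen union of α-prenyl enone 15 with dimethyl prenylmalonate 17. Enone 15 ⇒ Horner–Wadsworth–Emmons olefination of benzofuran-2-carbaldehyde 12 with prenylated ketophosphonate 14.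
- **Disconnections of the benzofuran:** 12 ⇒ benzofuran ester 10 ⇒ salicylaldehyde 7 + methyl bromoacetate 8. The 1,1-dimethylallyl group of 7 ⇒ aromatic Claisen shift of prenyl ether 4, made from 2,4,6-trihydroxybenzaldehyde 1.
- **Ring order:** ring A is bought, the furan ring is closed in step 4, and ring B is closed in step 10 and made aromatic in steps 12–14.

Key step: step 10

Remark: Ar = 4,6-bis(methoxymethoxy)-7-(2-methylbut-3-en-2-yl)-1-benzofuran-2-yl and prenyl = 3-methylbut-2-en-1-yl; conjugate bases that differ from a numbered compound only by a proton are not numbered apart; 18–23 are handled as mixtures of diastereomers, which is harmless because ring B ends up planar and the target has no stereocentre.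

## Route

Step 1
Reactants: 1 2,4,6-trihydroxybenzaldehyde
Product: 2 2-hydroxy-4,6-bis(methoxymethoxy)benzaldehyde
Conditions: MOMCl (2.1 equiv), i-Pr2NEt, CH2Cl2, 0 °C → rt
Reagents that add atoms: chloromethyl methyl ether (MOMCl), COCCl
Why: Williamson-type O-alkylation in which the para hydroxyl and one ortho hydroxyl react, after which the last ortho hydroxyl is held in a hydrogen bond to the formyl oxygen and should stay free when only two equivalents of reagent are offered.

Step 2
Reactants: 2 2-hydroxy-4,6-bis(methoxymethoxy)benzaldehyde; 3 prenyl bromide (1-bromo-3-methylbut-2-ene)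
Product: 4 2,4-bis(methoxymethoxy)-6-(prenyloxy)benzaldehyde
Conditions: K2CO3, DMF, 50 °C
Reagents that add atoms: none
Why: Williamson ether synthesis in which carbonate in a dipolar aprotic solvent breaks the chelate and the phenoxide displaces bromide at the primary allylic carbon (SN2).

Step 3
Reactants: 4 2,4-bis(methoxymethoxy)-6-(prenyloxy)benzaldehyde
Product: 7 2-hydroxy-4,6-bis(methoxymethoxy)-3-(2-methylbut-3-en-2-yl)benzaldehyde, via ortho-dienone 5 (not isolated), via aryl trimethylsilyl ether 6 (not isolated)
Conditions: N,O-bis(trimethylsilyl)acetamide (BSA, 3 equiv), PhNEt2, 185 °C, sealed tube, Ar; then K2CO3 (cat.), MeOH, rt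
Reagents that add atoms: none
Why: Aromatic Claisen rearrangement whose [3,3] shift can end productively only at C3, the one ortho carbon that bears hydrogen, and which inverts the allyl unit to the 1,1-dimethylallyl group; silylation of the phenol as it forms blocks its return to dienone 5, the species from which a Cope shift to C5, an abnormal Claisen process or ring closure onto the new alkene would start.

Step 4
Reactants: 7 2-hydroxy-4,6-bis(methoxymethoxy)-3-(2-methylbut-3-en-2-yl)benzaldehyde; 8 methyl bromoacetate
Product: 10 methyl 4,6-bis(methoxymethoxy)-7-(2-methylbut-3-en-2-yl)-1-benzofuran-2-carboxylate, via aryloxyacetate 9 (not isolated)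
Conditions: K2CO3, DMF, 60 → 100 °C
Reagents that add atoms: none
Why: O-alkylation followed by intramolecular aldol condensation (Rap–Stoermer-type benzofuran synthesis), in which the methylene of 9 is acidified by the ester, lies within five-ring reach of the formyl carbon, and loses water under the driving force of furan aromaticity.

Step 5
Reactants: 10 methyl 4,6-bis(methoxymethoxy)-7-(2-methylbut-3-en-2-yl)-1-benzofuran-2-carboxylate
Product: 11 Ar-CH2OH, [4,6-bis(methoxymethoxy)-7-(2-methylbut-3-en-2-yl)-1-benzofuran-2-yl]methanol
Conditions: LiAlH4, THF, 0 °C; Na2SO4·10H2O quench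
Reagents that add atoms: none
Why: Hydride reduction of an ester to the primary alcohol, a reagent class that leaves acetals and unactivated alkenes alone.

Step 6
Reactants: 11 Ar-CH2OH
Product: 12 Ar-CHO, 4,6-bis(methoxymethoxy)-7-(2-methylbut-3-en-2-yl)-1-benzofuran-2-carbaldehyde
Conditions: MnO2 (activated, excess), CH2Cl2, rt
Reagents that add atoms: none
Why: MnO2 oxidation of a heterobenzylic alcohol, which stops at the aldehyde under neutral conditions and does not attack isolated alkenes or MOM ethers.

Step 7
Reactants: 13 dimethyl (2-oxopropyl)phosphonate; 3 prenyl bromide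
Product: 14 dimethyl (6-methyl-2-oxohept-5-en-3-yl)phosphonate
Conditions: NaH (1.0 equiv), THF, 0 °C; 3 (0.95 equiv), 0 °C → rt
Reagents that add atoms: none
Why: C-alkylation of a stabilised β-ketophosphonate carbanion, in which the carbon between phosphorus and carbonyl is by far the most acidic site and a slight deficit of the halide limits double alkylation.

Step 8
Reactants: 12 Ar-CHO; 14 dimethyl (6-methyl-2-oxohept-5-en-3-yl)phosphonate
Product: 15 (3E)-3-(Ar-methylidene)-6-methylhept-5-en-2-one (α-prenyl enone)
Conditions: 14, NaH, THF, 0 °C; then 12, rt → 50 °C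
Reagents that add atoms: none
Why: Horner–Wadsworth–Emmons olefination, which places the double bond at the prenyl-bearing carbon (a direct aldol condensation of the parent ketone would react at its methyl group) and should favour the E isomer, a geometry that is in any case lost in step 10.

Step 9
Reactants: 16 dimethyl malonate; 3 prenyl bromide
Product: 17 dimethyl 2-prenylpropanedioate
Conditions: NaH (1.0 equiv), THF, 0 °C; 3 (0.9 equiv), rt
Reagents that add atoms: none
Why: Malonic ester alkylation (SN2 at the primary allylic bromide), kept at the mono stage by an excess of malonate.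

Step 10
Reactants: 15 α-prenyl enone; 17 dimethyl 2-prenylpropanedioate
Product: 19 methyl 6-Ar-1,5-diprenyl-2,4-dioxocyclohexane-1-carboxylate (mixture of diastereomers), via open-chain Michael adduct 18 (not isolated)
Conditions: 17 (1.5 equiv), NaOMe (1.5 equiv), MeOH (ca. 1 M), reflux; AcOH quench, 0 °C
Reagents that add atoms: none
Why: This is a Michael–Claisen annulation, the reaction type that converts enones and malonates into cyclohexane-1,3-diones (dimedone and olivetol-type constructions): methoxide deprotonates 17, and its carbanion adds reversibly to the β carbon of 15, which carries only hydrogen and the flat benzofuran, to give 18. After proton exchange the methyl-ketone enolate of 18 attacks one of the two equivalent ester carbonyls, expels methoxide and closes ring B by a 6-(enolexo)-exo-trig acyl substitution (Dieckmann-type closure). The new 1,3-dione is deprotonated at once at the CH2 between its carbonyls, and this stabilised enolate both drains the crowded, unfavourable Michael equilibrium and shields the non-enolisable β-keto ester from retro-Claisen opening. Three stereocentres arise (C1, C5 and C6 of the cyclohexanedione), governed only by reversibility of the addition and epimerisation at C5, and no control is needed because all three become sp2 carbons by step 14. The selectivities required are 1,4- over 1,2-addition and a single mode of closure: a fully substituted malonate carbanion cannot complete a Knoevenagel condensation, O-acylation to an enol lactone is reversible under methoxide, and the methyl group is the only acidic position of 18 that reaches an ester through a six-membered transition state, which fixes the oxygens meta and the prenyl groups ortho to the benzofuran-bearing carbon. The base-only medium leaves the MOM acetals and the three alkenes untouched.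

Step 11
Reactants: 19 methyl 6-Ar-1,5-diprenyl-2,4-dioxocyclohexane-1-carboxylate
Product: 21 5-Ar-4,6-diprenylcyclohexane-1,3-dione (constitutionally symmetric, mixture of diastereomers), via lithium carboxylate 20 (not isolated)
Conditions: LiCl (3 equiv), H2O (3 equiv), DMSO, 135 °C, Ar
Reagents that add atoms: none
Why: Krapcho demethoxycarbonylation, in which chloride attacks the unhindered O-methyl carbon (SN2) so that the crowding at the quaternary ester, which would slow saponification, does not matter, and β-keto carboxylate 20 loses CO2 in a near-neutral medium that spares MOM acetals and alkenes.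

Step 12
Reactants: 21 5-Ar-4,6-diprenylcyclohexane-1,3-dione
Product: 22 5-Ar-3-(methoxymethoxy)-4,6-diprenylcyclohex-2-en-1-one
Conditions: MOMCl (1.1 equiv), i-Pr2NEt, CH2Cl2, 0 °C; Et3N-washed silica
Reagents that add atoms: chloromethyl methyl ether (MOMCl), COCCl
Why: O-alkylation of a 1,3-dione enolate by a hard oxocarbenium-type electrophile (vinylogous ester formation), in which either oxygen of the symmetric dione gives the same constitution and the new MOM group can later leave together with the other two.

Step 13
Reactants: 22 5-Ar-3-(methoxymethoxy)-4,6-diprenylcyclohex-2-en-1-one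
Product: 23 6-Ar-4-(methoxymethoxy)-1,5-diprenyl-2-(trimethylsilyloxy)cyclohexa-1,3-diene
Conditions: LiN(i-Pr)2 (1.15 equiv), THF, −78 °C; Me3SiCl/Et3N, −78 → 0 °C; pentane, filtration, used crude
Reagents that add atoms: chlorotrimethylsilane, C[Si](C)(C)Cl
Why: Kinetic α′-deprotonation of a vinylogous ester (Stork–Danheiser-type cross-conjugated enolate) followed by O-silylation, in which the amide base at low temperature removes the hydrogen next to the carbonyl and not the γ hydrogen, and the hard silicon electrophile is taken up on oxygen, putting ring B at the dihydroarene level.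

Step 14
Reactants: 23 6-Ar-4-(methoxymethoxy)-1,5-diprenyl-2-(trimethylsilyloxy)cyclohexa-1,3-diene
Product: 25 3-Ar-5-(methoxymethoxy)-2,4-diprenylphenol, via aryl trimethylsilyl ether 24 (not isolated)
Conditions: DDQ (1.0 equiv, slow addition), 2,4,6-collidine, CH2Cl2, −40 → 0 °C; then K2CO3 (cat.), MeOH, rt
Reagents that add atoms: none
Why: Quinone dehydrogenation of a silyloxy cyclohexadiene, in which DDQ takes hydride from the Ar-bearing ring carbon to give a pentadienyl cation stabilised by both ring oxygens and the benzofuran, and the adjacent ring C–H is then the only acidified proton, so that, unlike a syn elimination from an α-seleno or α-sulfinyl ketone (which could run toward the allylic CH2 and needs electrophilic selenium and peroxide beside three alkenes), the new unsaturation cannot end up in a prenyl chain.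

Step 15
Reactants: 25 3-Ar-5-(methoxymethoxy)-2,4-diprenylphenol
Product: 26 5-[4,6-dihydroxy-7-(2-methylbut-3-en-2-yl)-1-benzofuran-2-yl]-4,6-diprenylbenzene-1,3-diol (CNP0115465.0)
Conditions: conc. aq. HCl (cat.), MeOH, rt → 40 °C, Ar, stopped at full conversion
Reagents that add atoms: none
Why: Acid-catalysed transacetalisation (MOM cleavage), in which each aryl formaldehyde acetal exchanges with methanol through its oxocarbenium ion at an acidity too low to protonate the alkenes at a useful rate, so chroman or dihydrofuran closure onto the neighbouring phenols should not set in.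

## Compound list

1 | 2,4,6-trihydroxybenzaldehyde | O=Cc1c(O)cc(O)cc1O | starting material
2 | 2-hydroxy-4,6-bis(methoxymethoxy)benzaldehyde | O=Cc1c(O)cc(OCOC)cc1OCOC | intermediate
3 | prenyl bromide | CC(C)=CCBr | starting material
4 | 2,4-bis(methoxymethoxy)-6-(prenyloxy)benzaldehyde | O=Cc1c(OCC=C(C)C)cc(OCOC)cc1OCOC | intermediate
5 | 2,4-bis(methoxymethoxy)-5-(2-methylbut-3-en-2-yl)-6-oxocyclohexa-1,3-diene-1-carbaldehyde (racemic ortho-dienone, not isolated) | O=CC1=C(OCOC)C=C(OCOC)C(C(C)(C)C=C)C1=O | intermediate
6 | 4,6-bis(methoxymethoxy)-3-(2-methylbut-3-en-2-yl)-2-(trimethylsilyloxy)benzaldehyde (not isolated) | O=Cc1c(O[Si](C)(C)C)c(C(C)(C)C=C)c(OCOC)cc1OCOC | intermediate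
7 | 2-hydroxy-4,6-bis(methoxymethoxy)-3-(2-methylbut-3-en-2-yl)benzaldehyde | O=Cc1c(O)c(C(C)(C)C=C)c(OCOC)cc1OCOC | intermediate
8 | methyl bromoacetate | COC(=O)CBr | starting material
9 | methyl 2-[2-formyl-3,5-bis(methoxymethoxy)-6-(2-methylbut-3-en-2-yl)phenoxy]acetate (not isolated) | COC(=O)COc1c(C=O)c(OCOC)cc(OCOC)c1C(C)(C)C=C | intermediate
10 | methyl 4,6-bis(methoxymethoxy)-7-(2-methylbut-3-en-2-yl)-1-benzofuran-2-carboxylate | COC(=O)c1cc2c(OCOC)cc(OCOC)c(C(C)(C)C=C)c2o1 | intermediate
11 | [4,6-bis(methoxymethoxy)-7-(2-methylbut-3-en-2-yl)-1-benzofuran-2-yl]methanol | OCc1cc2c(OCOC)cc(OCOC)c(C(C)(C)C=C)c2o1 | intermediate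
12 | 4,6-bis(methoxymethoxy)-7-(2-methylbut-3-en-2-yl)-1-benzofuran-2-carbaldehyde | O=Cc1cc2c(OCOC)cc(OCOC)c(C(C)(C)C=C)c2o1 | intermediate
13 | dimethyl (2-oxopropyl)phosphonate | COP(=O)(OC)CC(C)=O | starting material
14 | dimethyl (6-methyl-2-oxohept-5-en-3-yl)phosphonate | COP(=O)(OC)C(CC=C(C)C)C(C)=O | intermediate
15 | (3E)-3-(Ar-methylidene)-6-methylhept-5-en-2-one | CC(=O)/C(CC=C(C)C)=C/c1cc2c(OCOC)cc(OCOC)c(C(C)(C)C=C)c2o1 | intermediate
16 | dimethyl malonate | COC(=O)CC(=O)OC | starting material
17 | dimethyl 2-prenylpropanedioate | COC(=O)C(CC=C(C)C)C(=O)OC | intermediate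
18 | dimethyl 2-(2-acetyl-1-Ar-5-methylhex-4-en-1-yl)-2-prenylpropanedioate (not isolated) | COC(=O)C(CC=C(C)C)(C(=O)OC)C(c1cc2c(OCOC)cc(OCOC)c(C(C)(C)C=C)c2o1)C(CC=C(C)C)C(C)=O | intermediate
19 | methyl 6-Ar-1,5-diprenyl-2,4-dioxocyclohexane-1-carboxylate | COC(=O)C1(CC=C(C)C)C(=O)CC(=O)C(CC=C(C)C)C1c1cc2c(OCOC)cc(OCOC)c(C(C)(C)C=C)c2o1 | intermediate
20 | lithium 6-Ar-1,5-diprenyl-2,4-dioxocyclohexane-1-carboxylate (not isolated) | [Li+].[O-]C(=O)C1(CC=C(C)C)C(=O)CC(=O)C(CC=C(C)C)C1c1cc2c(OCOC)cc(OCOC)c(C(C)(C)C=C)c2o1 | intermediate
21 | 5-Ar-4,6-diprenylcyclohexane-1,3-dione | O=C1CC(=O)C(CC=C(C)C)C(c2cc3c(OCOC)cc(OCOC)c(C(C)(C)C=C)c3o2)C1CC=C(C)C | intermediate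
22 | 5-Ar-3-(methoxymethoxy)-4,6-diprenylcyclohex-2-en-1-one | O=C1C=C(OCOC)C(CC=C(C)C)C(c2cc3c(OCOC)cc(OCOC)c(C(C)(C)C=C)c3o2)C1CC=C(C)C | intermediate
23 | 6-Ar-4-(methoxymethoxy)-1,5-diprenyl-2-(trimethylsilyloxy)cyclohexa-1,3-diene | C[Si](C)(C)OC1=C(CC=C(C)C)C(c2cc3c(OCOC)cc(OCOC)c(C(C)(C)C=C)c3o2)C(CC=C(C)C)C(OCOC)=C1 | intermediate
24 | [3-Ar-5-(methoxymethoxy)-2,4-diprenylphenoxy]trimethylsilane (not isolated) | C=CC(C)(C)c1c(OCOC)cc(OCOC)c2cc(-c3c(CC=C(C)C)c(O[Si](C)(C)C)cc(OCOC)c3CC=C(C)C)oc12 | intermediate
25 | 3-Ar-5-(methoxymethoxy)-2,4-diprenylphenol | C=CC(C)(C)c1c(OCOC)cc(OCOC)c2cc(-c3c(CC=C(C)C)c(O)cc(OCOC)c3CC=C(C)C)oc12 | intermediate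
26 | 5-[4,6-dihydroxy-7-(2-methylbut-3-en-2-yl)-1-benzofuran-2-yl]-4,6-diprenylbenzene-1,3-diol (CNP0115465.0) | C=CC(C)(C)c1c(O)cc(O)c2cc(-c3c(CC=C(C)C)c(O)cc(O)c3CC=C(C)C)oc12 | target

## Step count

Total step count: 15.
Longest linear sequence: 13 steps (steps 1–6, 8, 10–15). Steps 7 and 9 are one-step side branches.

## Steps most likely to fail

**Step 10.**
- What may go wrong: the addition of a fully substituted malonate carbanion to an α-branched, β-heteroaryl enone may stall. Retro-Michael cleavage, reversible methoxide addition and self-condensation of the enone through its methyl ketone could then outrun ring closure.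
- Fallback: bring in the second prenyl group after the ring is closed. Setting out from 15, unsubstituted dimethyl malonate 16 (NaOMe, MeOH, reflux) undergoes the far less crowded Michael–Claisen annulation and should give methyl 6-Ar-5-prenyl-2,4-dioxocyclohexane-1-carboxylate F1.
- The dianion of F1 is then formed with LiN(i-Pr)2 (2.2 equiv) in THF/DMPU at −78 → −30 °C. The CH2 between the ketones is deprotonated first, then the C1–H between ketone and ester.
- One equivalent of 3 alkylates this dianion at the last formed, more basic carbanion C1. This rejoins the route at 19.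

**Step 3.**
- What may go wrong: onward Cope migration of the 1,1-dimethylallyl group from C3 to the free C5 (para to the migrating oxygen), which turns it back into a normal prenyl group, may outrun the silyl trapping. Thermal loss of the prenyl ether is also possible.
- Fallback: move the migrating ether to an oxygen whose para carbon cannot accept the group, and close the furan first. Setting out from 1, the only non-chelated hydroxyl is alkylated with 3 (K2CO3, 1 equiv, acetone, rt) to give 2,6-dihydroxy-4-(prenyloxy)benzaldehyde F2.
- One of the two equivalent ortho hydroxyls of F2 is carried through the furan closure with 8 (K2CO3, DMF, heat) to give methyl 4-hydroxy-6-(prenyloxy)-1-benzofuran-2-carboxylate F3.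
- MOMCl/i-Pr2NEt then gives methyl 4-(methoxymethoxy)-6-(prenyloxy)-1-benzofuran-2-carboxylate F4.
- Heating F4 in PhNEt2 brings about the Claisen shift. The para position is now the ring-fusion carbon C3a. C7 is favoured over C5 by the higher double-bond character of the C6–C7 bond and by the tied-back furan oxygen next to it. This should give methyl 6-hydroxy-4-(methoxymethoxy)-7-(2-methylbut-3-en-2-yl)-1-benzofuran-2-carboxylate F5.
- A last MOM protection of F5 rejoins the route at 10.

**Step 14.**
- What may go wrong: hydride transfer from the crowded ring methine may be slow. Protodesilylation back to the enone stage, or over-oxidation at the benzylic–allylic CH2 groups once ring B is aromatic, could then take over.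
- Fallback: merge ester removal and dehydrogenation in one palladium-catalysed event. Commercial diallyl malonate is alkylated with 3 (NaH, THF) to give diallyl 2-prenylpropanedioate F6.
- Setting out from 15, F6 is annulated as in step 10 (NaOCH2CH=CH2, allyl alcohol, reflux) to give allyl 6-Ar-1,5-diprenyl-2,4-dioxocyclohexane-1-carboxylate F7.
- MOMCl/i-Pr2NEt caps the less hindered dione oxygen to give allyl 6-Ar-4-(methoxymethoxy)-1,5-diprenyl-2-oxocyclohex-3-ene-1-carboxylate F8. The regioisomeric enol ether, if it forms, converges on the same phenol.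
- Pd(OAc)2/dppe (cat.) in refluxing MeCN then effects decarboxylation–dehydrogenation of the allyl β-keto ester (Tsuji type). Zerovalent palladium ionises the allyl ester, CO2 leaves, and the palladium enolate undergoes β-hydride elimination toward the ring methine. Any elimination into the side chain can be undone by re-addition of the palladium hydride. Propene is released, and the cross-conjugated dienone tautomerises irreversibly to the phenol.
- The route is rejoined at 25, and steps 11–14 drop out.

## Further compounds

F1 | step 10 | methyl 6-Ar-5-prenyl-2,4-dioxocyclohexane-1-carboxylate | COC(=O)C1C(=O)CC(=O)C(CC=C(C)C)C1c1cc2c(OCOC)cc(OCOC)c(C(C)(C)C=C)c2o1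
F2 | step 3 | 2,6-dihydroxy-4-(prenyloxy)benzaldehyde | O=Cc1c(O)cc(OCC=C(C)C)cc1O
F3 | step 3 | methyl 4-hydroxy-6-(prenyloxy)-1-benzofuran-2-carboxylate | COC(=O)c1cc2c(O)cc(OCC=C(C)C)cc2o1
F4 | step 3 | methyl 4-(methoxymethoxy)-6-(prenyloxy)-1-benzofuran-2-carboxylate | COC(=O)c1cc2c(OCOC)cc(OCC=C(C)C)cc2o1
F5 | step 3 | methyl 6-hydroxy-4-(methoxymethoxy)-7-(2-methylbut-3-en-2-yl)-1-benzofuran-2-carboxylate | COC(=O)c1cc2c(OCOC)cc(O)c(C(C)(C)C=C)c2o1
F6 | step 14 | diallyl 2-prenylpropanedioate | C=CCOC(=O)C(CC=C(C)C)C(=O)OCC=C
F7 | step 14 | allyl 6-Ar-1,5-diprenyl-2,4-dioxocyclohexane-1-carboxylate | C=CCOC(=O)C1(CC=C(C)C)C(=O)CC(=O)C(CC=C(C)C)C1c1cc2c(OCOC)cc(OCOC)c(C(C)(C)C=C)c2o1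
F8 | step 14 | allyl 6-Ar-4-(methoxymethoxy)-1,5-diprenyl-2-oxocyclohex-3-ene-1-carboxylate | C=CCOC(=O)C1(CC=C(C)C)C(=O)C=C(OCOC)C(CC=C(C)C)C1c1cc2c(OCOC)cc(OCOC)c(C(C)(C)C=C)c2o1
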